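**Retrosynthetic overview**
1. Stephaflavone B ⇐ its 5-O-methyl ether on the C3-linked (4'-hydroxy) flavone unit, by chelation-controlled BCl3 demethylation.
2. Ring C of the C3-linked unit ⇐ cyclodehydration of a 2-aryl-1,3-diketone whose 2-aryl group is C6 of the intact 4'-methoxyflavone unit.
3. Key C3–C6'' bond ⇐ electrophilic α-keto carbenoid (enolonium equivalent) from a 2-diazo-1,3-diketone plus the unfunctionalised C6–H of 5-hydroxy-7,4'-dimethoxyflavone; two natively nucleophilic carbons are joined with no halide or boron on either partner.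
4. Diazo diketone ⇐ Claisen condensation of 2',4',6'-trimethoxyacetophenone with methyl 4-(benzyloxy)benzoate, then diazo transfer; flavone partner ⇐ apigenin by 7,4'-di-O-methylation.
5. Ring order: the C6-linked flavone is complete from the start; ring C of the C3-linked flavone is closed only after the inter-unit bond exists.

Assumption: the SMILES has no stereocentre and no axial descriptor, so the target is made as the constitution drawn; the hindered C3–C6'' axis is formed without control and no enantioselective step is needed.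

**Step 1**
Reactants: 1 2',4',6'-trimethoxyacetophenone; 2 methyl 4-(benzyloxy)benzoate
Product: 3 1-[4-(benzyloxy)phenyl]-3-(2,4,6-trimethoxyphenyl)propane-1,3-dione
Conditions: NaH (3 equiv), THF, 65 °C; then 1 M HCl
Reagents that add atoms: none
Why: Crossed Claisen condensation in which the methyl-ketone enolate of 1 acylates on the non-enolisable ester 2 and the product is drawn off as its stabilised sodium diketonate; no stereocentre is formed.

**Step 2**
Reactants: 3 1-[4-(benzyloxy)phenyl]-3-(2,4,6-trimethoxyphenyl)propane-1,3-dione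
Product: 4 1-[4-(benzyloxy)phenyl]-2-diazo-3-(2,4,6-trimethoxyphenyl)propane-1,3-dione
Conditions: p-ABSA (1.2 equiv), Et3N (2 equiv), MeCN, 0 → 20 °C
Reagents that add atoms: 4-acetamidobenzenesulfonyl azide (p-ABSA), CC(=O)Nc1ccc(cc1)S(=O)(=O)N=[N+]=[N-]
Why: Regitz diazo transfer to the doubly activated methylene of the 1,3-diketone, the sulfonyl azide leaving as its sulfonamide while the aryl ethers are untouched.

**Step 3**
Reactants: 5 apigenin
Product: 7 5-hydroxy-7-methoxy-2-(4-methoxyphenyl)-4H-chromen-4-one (apigenin 7,4'-dimethyl ether), via genkwanin 6 (not isolated)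
Conditions: MeI (2.2 equiv), K2CO3 (2.5 equiv), DMF, 20 °C
Reagents that add atoms: iodomethane, CI
Why: Williamson O-methylation that stops at two methyl groups because the 5-OH is hydrogen-bonded to the C4 carbonyl and is not deprotonated by K2CO3; the more acidic 7-OH reacts first, then the 4'-OH.

**Step 4**
Reactants: 4 1-[4-(benzyloxy)phenyl]-2-diazo-3-(2,4,6-trimethoxyphenyl)propane-1,3-dione; 7 5-hydroxy-7-methoxy-2-(4-methoxyphenyl)-4H-chromen-4-one
Product: 8 6-{1-[4-(benzyloxy)phenyl]-1,3-dioxo-3-(2,4,6-trimethoxyphenyl)propan-2-yl}-5-hydroxy-7-methoxy-2-(4-methoxyphenyl)-4H-chromen-4-one (racemic, enolisable methine)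
Conditions: Rh2(OAc)4 (2 mol%), 7 (3 equiv, excess recovered), ClCH2CH2Cl, 80 °C, 4 added over 4 h
Reagents that add atoms: none
Why: Proposed new method: Rh2(OAc)4 strips N2 from 4 to give a divalent-rhodium α,α'-diketo carbenoid, an enolonium equivalent with an electrophilic α-carbon, which the phloroglucinol-type ring of 7 attacks by electrophilic aromatic substitution (formal C–H insertion) at C6, the site ortho to the chelated 5-OH that iodinating electrophiles choose in free-5-hydroxy-7-methoxyflavones (C8 takes over only when O5 is alkylated), while the chelated O–H is a poor donor for O–H insertion and the ortho-methoxy groups of 4 can only form reversible oxonium ylides; the closest known reaction type is the dirhodium-catalysed arylation of diazomalonates and 2-diazo-1,3-diones by electron-rich arenes such as 1,3,5-trimethoxybenzene and indoles; the new methine is racemic and is erased in step 5.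

**Step 5**
Reactants: 8 6-{1-[4-(benzyloxy)phenyl]-1,3-dioxo-3-(2,4,6-trimethoxyphenyl)propan-2-yl}-5-hydroxy-7-methoxy-2-(4-methoxyphenyl)-4H-chromen-4-one
Product: 10 5-hydroxy-6-[2-(4-hydroxyphenyl)-5,7-dimethoxy-4-oxo-4H-chromen-3-yl]-7-methoxy-2-(4-methoxyphenyl)-4H-chromen-4-one, via triphenolic 1,3-diketone 9 (not isolated)
Conditions: BCl3 (8 equiv), C6HMe5 (3 equiv), CH2Cl2, −78 → 20 °C; MeOH quench, then 60 °C, 1 h (HCl formed in situ); aqueous work-up
Reagents that add atoms: none
Why: BCl3 cleaves the benzyl ether (cation trapped by pentamethylbenzene) and, by chelation to the benzoyl carbonyl, one of the two equivalent ortho-methoxy groups, after which acid-catalysed cyclodehydration of the o-hydroxyaryl 1,3-diketone (closing stage of the Baker–Venkataraman flavone synthesis) forms the six-membered pyranone in preference to furan closure by the chelated, doubly flanked 5-OH of the other unit, the same preference that lets 2'-hydroxyisoflavones be made from 2,2'-dihydroxydeoxybenzoins.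

**Step 6**
Reactants: 10 5-hydroxy-6-[2-(4-hydroxyphenyl)-5,7-dimethoxy-4-oxo-4H-chromen-3-yl]-7-methoxy-2-(4-methoxyphenyl)-4H-chromen-4-one
Product: 11 stephaflavone B, 5-hydroxy-6-[5-hydroxy-2-(4-hydroxyphenyl)-7-methoxy-4-oxo-4H-chromen-3-yl]-7-methoxy-2-(4-methoxyphenyl)-4H-chromen-4-one
Conditions: BCl3 (5 equiv), CH2Cl2, 0 → 20 °C; then 1 M HCl, 40 °C
Reagents that add atoms: none
Why: Chelation-controlled Lewis-acid demethylation in which BCl3 bound to the C4 carbonyl cleaves only the peri 5-methoxy group, leaving the two 7-methoxy groups and the 4'-methoxy group intact.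

**Compound list**
1 | 2',4',6'-trimethoxyacetophenone (achiral) | CC(=O)c1c(OC)cc(OC)cc1OC | starting material
2 | methyl 4-(benzyloxy)benzoate (achiral) | COC(=O)c1ccc(OCc2ccccc2)cc1 | starting material
3 | 1-[4-(benzyloxy)phenyl]-3-(2,4,6-trimethoxyphenyl)propane-1,3-dione (achiral) | COc1cc(OC)c(C(=O)CC(=O)c2ccc(OCc3ccccc3)cc2)c(OC)c1 | intermediate
4 | 1-[4-(benzyloxy)phenyl]-2-diazo-3-(2,4,6-trimethoxyphenyl)propane-1,3-dione (achiral) | COc1cc(OC)c(C(=O)C(=[N+]=[N-])C(=O)c2ccc(OCc3ccccc3)cc2)c(OC)c1 | intermediate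
5 | apigenin, 5,7-dihydroxy-2-(4-hydroxyphenyl)-4H-chromen-4-one (achiral) | O=c1cc(-c2ccc(O)cc2)oc2cc(O)cc(O)c12 | starting material
6 | genkwanin, 5-hydroxy-2-(4-hydroxyphenyl)-7-methoxy-4H-chromen-4-one (achiral) | COc1cc(O)c2c(c1)oc(-c1ccc(O)cc1)cc2=O | intermediate (not isolated)
7 | 5-hydroxy-7-methoxy-2-(4-methoxyphenyl)-4H-chromen-4-one (achiral) | COc1ccc(-c2cc(=O)c3c(O)cc(OC)cc3o2)cc1 | intermediate
8 | 6-{1-[4-(benzyloxy)phenyl]-1,3-dioxo-3-(2,4,6-trimethoxyphenyl)propan-2-yl}-5-hydroxy-7-methoxy-2-(4-methoxyphenyl)-4H-chromen-4-one (racemic methine) | COc1ccc(-c2cc(=O)c3c(O)c(C(C(=O)c4c(OC)cc(OC)cc4OC)C(=O)c4ccc(OCc5ccccc5)cc4)c(OC)cc3o2)cc1 | intermediate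
9 | 5-hydroxy-6-[1-(2-hydroxy-4,6-dimethoxyphenyl)-3-(4-hydroxyphenyl)-1,3-dioxopropan-2-yl]-7-methoxy-2-(4-methoxyphenyl)-4H-chromen-4-one (racemic methine) | COc1ccc(-c2cc(=O)c3c(O)c(C(C(=O)c4c(O)cc(OC)cc4OC)C(=O)c4ccc(O)cc4)c(OC)cc3o2)cc1 | intermediate (not isolated)
10 | 5-hydroxy-6-[2-(4-hydroxyphenyl)-5,7-dimethoxy-4-oxo-4H-chromen-3-yl]-7-methoxy-2-(4-methoxyphenyl)-4H-chromen-4-one (no stereocentre) | COc1ccc(-c2cc(=O)c3c(O)c(-c4c(-c5ccc(O)cc5)oc5cc(OC)cc(OC)c5c4=O)c(OC)cc3o2)cc1 | intermediate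
11 | stephaflavone B (no stereocentre) | COc1ccc(-c2cc(=O)c3c(O)c(-c4c(-c5ccc(O)cc5)oc5cc(OC)cc(O)c5c4=O)c(OC)cc3o2)cc1 | target

**Totals**
Total steps: 6 (isolated products 3, 4, 7, 8, 10, 11).
Longest linear sequence: 5 steps (1 → 3 → 4 → 8 → 10 → 11); step 3 is a one-step branch.

**Three steps most likely to fail**

Step 4 (key coupling). The carbenoid may attack C8 instead of C6, insert into the 5-O–H, add to C3 of the pyranone of 7, undergo Wolff rearrangement, or attack the trimethoxyphenyl ring of a second molecule of 4. Slow addition of 4 to excess 7 addresses only the last of these. The fallback sets out from 4 and 7 and comes back to the route at 8. Diazo compound 4 is oxidised with dimethyldioxirane (acetone, 0 °C) to the vicinal tricarbonyl 1-[4-(benzyloxy)phenyl]-3-(2,4,6-trimethoxyphenyl)propane-1,2,3-trione F1, whose central carbonyl is the same α-keto electrophile in closed-shell form. Flavone 7 is converted into its bromomagnesium phenoxide (EtMgBr, CH2Cl2/toluene, 0 → 20 °C) and adds to F1 through C6, the only carbon ortho to the magnesium-bound oxygen, since the electrophile is delivered inside the magnesium chelate (ortho-specific hydroxyalkylation). This gives racemic 6-{1-[4-(benzyloxy)phenyl]-2-hydroxy-1,3-dioxo-3-(2,4,6-trimethoxyphenyl)propan-2-yl}-5-hydroxy-7-methoxy-2-(4-methoxyphenyl)-4H-chromen-4-one F2. SmI2 (THF–MeOH, −78 °C) then cleaves the C–OH bond flanked by the two ketones and gives 8.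

Step 5 (unmasking and ring closure). The free 5-OH of the 4'-methoxyflavone unit sits ortho to the diketone methine and could close a furan onto the 4-hydroxybenzoyl carbonyl instead of the desired pyranone; BCl3 could also under- or over-cleave. The fallback closes ring C by aryl C–O bond formation under base, where no phenol–ketone condensation can occur; it sets out from 2 and 7 and comes back to the route at 11. Commercial 1-bromo-3,5-dimethoxybenzene is acetylated (AcCl, AlCl3, CH2Cl2, 0 °C) to 1-(2-bromo-4,6-dimethoxyphenyl)ethan-1-one F3. Claisen condensation of F3 with 2 (NaH, THF) gives 1-[4-(benzyloxy)phenyl]-3-(2-bromo-4,6-dimethoxyphenyl)propane-1,3-dione F4, and diazo transfer as in step 2 gives 1-[4-(benzyloxy)phenyl]-3-(2-bromo-4,6-dimethoxyphenyl)-2-diazopropane-1,3-dione F5. Coupling with 7 under the step 4 conditions gives racemic 6-{1-[4-(benzyloxy)phenyl]-3-(2-bromo-4,6-dimethoxyphenyl)-1,3-dioxopropan-2-yl}-5-hydroxy-7-methoxy-2-(4-methoxyphenyl)-4H-chromen-4-one F6. CuI with 1,10-phenanthroline and Cs2CO3 in DMF at 100 °C effects intramolecular O-arylation of the diketone enolate and gives 6-{2-[4-(benzyloxy)phenyl]-5,7-dimethoxy-4-oxo-4H-chromen-3-yl}-5-hydroxy-7-methoxy-2-(4-methoxyphenyl)-4H-chromen-4-one F7. BCl3 with pentamethylbenzene (CH2Cl2, −78 → 20 °C) then removes the benzyl group and the peri methyl group together and gives 11.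

Step 1 (Claisen condensation). The di-ortho-substituted ketone 1 may condense sluggishly, and the product can suffer retro-Claisen cleavage under prolonged heating with base. The fallback sets out from 1 and comes back to the route at 3. The lithium enolate of 1 (LiN(iPr)2, THF, −78 °C) adds to 4-(benzyloxy)benzaldehyde to give racemic 3-[4-(benzyloxy)phenyl]-3-hydroxy-1-(2,4,6-trimethoxyphenyl)propan-1-one F8, and Dess–Martin periodinane (CH2Cl2, 20 °C) oxidises the carbinol to diketone 3.

**Further compounds**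
F1 | step 4 | 1-[4-(benzyloxy)phenyl]-3-(2,4,6-trimethoxyphenyl)propane-1,2,3-trione | COc1cc(OC)c(C(=O)C(=O)C(=O)c2ccc(OCc3ccccc3)cc2)c(OC)c1
F2 | step 4 | 6-{1-[4-(benzyloxy)phenyl]-2-hydroxy-1,3-dioxo-3-(2,4,6-trimethoxyphenyl)propan-2-yl}-5-hydroxy-7-methoxy-2-(4-methoxyphenyl)-4H-chromen-4-one (racemic) | COc1ccc(-c2cc(=O)c3c(O)c(C(O)(C(=O)c4c(OC)cc(OC)cc4OC)C(=O)c4ccc(OCc5ccccc5)cc4)c(OC)cc3o2)cc1
F3 | step 5 | 1-(2-bromo-4,6-dimethoxyphenyl)ethan-1-one | CC(=O)c1c(Br)cc(OC)cc1OC
F4 | step 5 | 1-[4-(benzyloxy)phenyl]-3-(2-bromo-4,6-dimethoxyphenyl)propane-1,3-dione | COc1cc(Br)c(C(=O)CC(=O)c2ccc(OCc3ccccc3)cc2)c(OC)c1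
F5 | step 5 | 1-[4-(benzyloxy)phenyl]-3-(2-bromo-4,6-dimethoxyphenyl)-2-diazopropane-1,3-dione | COc1cc(Br)c(C(=O)C(=[N+]=[N-])C(=O)c2ccc(OCc3ccccc3)cc2)c(OC)c1
F6 | step 5 | 6-{1-[4-(benzyloxy)phenyl]-3-(2-bromo-4,6-dimethoxyphenyl)-1,3-dioxopropan-2-yl}-5-hydroxy-7-methoxy-2-(4-methoxyphenyl)-4H-chromen-4-one (racemic) | COc1ccc(-c2cc(=O)c3c(O)c(C(C(=O)c4c(Br)cc(OC)cc4OC)C(=O)c4ccc(OCc5ccccc5)cc4)c(OC)cc3o2)cc1
F7 | step 5 | 6-{2-[4-(benzyloxy)phenyl]-5,7-dimethoxy-4-oxo-4H-chromen-3-yl}-5-hydroxy-7-methoxy-2-(4-methoxyphenyl)-4H-chromen-4-one | COc1ccc(-c2cc(=O)c3c(O)c(-c4c(-c5ccc(OCc6ccccc6)cc5)oc5cc(OC)cc(OC)c5c4=O)c(OC)cc3o2)cc1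
F8 | step 1 | 3-[4-(benzyloxy)phenyl]-3-hydroxy-1-(2,4,6-trimethoxyphenyl)propan-1-one (racemic) | COc1cc(OC)c(C(=O)CC(O)c2ccc(OCc3ccccc3)cc2)c(OC)c1
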